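The seven-membered ring (C1, C5, C6–C10) bears oxygen on C6 and C10, the two atoms flanking the C1–C5 fusion bond. A transannular C6–C10 bond therefore recasts it as a cyclobutane-1,2-diol held between two cyclopentanes, the [2+2] adduct of 3-methylcyclopent-2-enone and a symmetric 4-methylcyclopentene-1,2-diol bis(silyl ether). One enantioselective photocycloaddition forms C1–C10 and C5–C6, fixes quaternary C1 and unites twelve skeletal carbons. The rigid adduct first receives the C4 isopropyl carbinol from its convex face. Glycol cleavage then releases the hydroazulene-6,10-dione, C5 is equilibrated, C6 is reduced under C4–OH direction, and C10 is set by reduction and inversion.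

Key step: step 2

Numbering and faces:
- C1 is the methyl-bearing fusion carbon, C2 and C3 are cyclopentane CH2, C4 is the isopropyl carbinol carbon, and C5 is the fusion CH.
- C6 is the acyloxy CH, C7 is CH2, C8 is the methyl-bearing alkene carbon, C9 is the alkene CH, and C10 is the free carbinol CH.
- β is the face of the C1 methyl group and α is the opposite face.
- In this numbering the target is (1S,4R,5S,6S,10R): 4β-OH, 5α-H, 6α-anisoyloxy, 10α-OH.
- The photoadduct holds five stereocentres (C1, C5, C6, C8, C10). A C8 epimer, if formed, converges at compound 19.

Assumption: the sense of induction of the oxazaborolidine is inferred by analogy and has to be verified on 5. Both antipodes of the catalyst are equally accessible, and the one that leaves the Si face of the enone β-carbon open is used.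

Step 1
Reactants: 1 dimethyl 3-methylglutarate; 2 chlorotrimethylsilane
Product: 3 4-methyl-1,2-bis(trimethylsilyloxy)cyclopentene
Conditions: Na, TMSCl, toluene, reflux
Reagents that add atoms: chlorotrimethylsilane (2), C[Si](C)(C)Cl
Why: Acyloin condensation in its Rühlmann form: sodium couples the two ester carbonyl groups reductively and chlorotrimethylsilane traps both the enediolate and the methoxide, which shuts down Dieckmann cyclisation, five-membered ring closure of glutarates being a standard case in which no stereocentre arises.

Step 2
Reactants: 3 4-methyl-1,2-bis(trimethylsilyloxy)cyclopentene (excess); 4 3-methylcyclopent-2-enone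
Product: 5 cis-anti-cis tricyclic ketone
Conditions: hν (366 nm), AlBr3-activated (S)-3,3-diphenyl-1-(2,4,6-trifluorophenyl)tetrahydro-1H,3H-pyrrolo[1,2-c][1,3,2]oxazaborole (50 mol %), CH2Cl2, −75 °C
Reagents that add atoms: none
Why: Proposed new method: coordination of 4 to the cationic boron Lewis acid shifts its ππ* band to longer wavelength, so that 366 nm light excites the bound enone selectively; after intersystem crossing the triplet adds to the electron-rich alkene 3 to give a 1,4-diradical that closes the cyclobutane. The closest known reactions are the racemic photocycloaddition of cyclopentenones to 1,2-bis(trimethylsilyloxy)cycloalkenes and the oxazaborolidine–AlBr3-catalysed enantioselective intermolecular [2+2] photocycloaddition of cyclic enones to simple alkenes; what is new is their combination on a silyl enediol ether and a cyclopentenone. The only ring formed, the four-membered ring C1–C5–C6–C10, closes by recombination of the diradical (formal [2+2], bonds C1–C10 and C5–C6). The absolute configuration at C1 is fixed by the aryl groups of the catalyst, which shield one face of the bound enone so that 3 adds to the Si face of the β-carbon; C5 follows because only a cis-fused bicyclo[3.2.0]heptanone is attainable, C6 and C10 are cis for the same reason and place their ring anti to the cyclopentanone for steric reasons, and C8 results from approach anti to its methyl group and is erased in step 11. No regiochemical question arises because C6 and C10 of 3 are equivalent by symmetry. The dark conjugate addition of the silyl enol ether should be slow at −75 °C because it would have to join two fully substituted carbons, and the catalyst is preformed with a slight excess of oxazaborolidine so that no free AlBr3 meets the silyl ethers.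

Step 3
Reactants: 5 cis-anti-cis tricyclic ketone
Product: 6 C3=C4 enol triflate
Conditions: KN(SiMe3)2, THF, −78 °C; PhNTf2, −78 to 0 °C
Reagents that add atoms: N-phenylbis(trifluoromethanesulfonimide), O=S(=O)(N(c1ccccc1)S(=O)(=O)C(F)(F)F)C(F)(F)F
Why: Enol triflate formation from a kinetic enolate: only the C3 methylene can be deprotonated, because the C5–H bond belongs to the cyclobutane and its enolate would be severely strained, so O-sulfonylation with PhNTf2 fixes the double bond between C3 and C4.

Step 4
Reactants: 6 C3=C4 enol triflate; 7 isopropylmagnesium chloride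
Product: 8 4-isopropyl C3=C4 alkene
Conditions: iPrMgCl, Fe(acac)3 (10 mol %), THF–NMP, −30 to 0 °C
Reagents that add atoms: isopropylmagnesium chloride (7), CC(C)[Mg]Cl
Why: Iron-catalysed Kumada-type cross-coupling of an enol triflate with an alkyl Grignard reagent, which is fast below 0 °C, accepts secondary alkyl groups without isomerisation and leaves silyl ethers alone, attaches the last three skeletal carbons to C4.

Step 5
Reactants: 8 4-isopropyl C3=C4 alkene
Product: 9 3β,4β-epoxide
Conditions: dimethyldioxirane, acetone–CH2Cl2, 0 °C
Reagents that add atoms: dimethyldioxirane, CC1(C)OO1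
Why: Epoxidation of a trisubstituted alkene with a neutral dioxirane: the concave face of the bicyclo[3.2.0]heptene is closed by the endo C6 silyloxy group, so oxygen is delivered to the convex face that carries H5 and the C1 methyl group, which sets the C4–O bond β as in the target, while neutral conditions avoid cyclobutylcarbinyl cation rearrangement.

Step 6
Reactants: 9 3β,4β-epoxide
Product: 11 tricyclic 4β,6,10-triol, via bis-TMS carbinol 10 (not isolated)
Conditions: lithium 4,4'-di-tert-butylbiphenylide, THF, −78 °C; then MeOH, −78 °C to rt
Reagents that add atoms: none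
Why: Reductive epoxide opening by electron transfer (the arene radical anion version of the lithium–amine reduction of hindered epoxides) breaks the C3–O bond to give the less substituted organolithium and the tertiary alkoxide, needs no rear-side approach through the blocked concave face and leaves the C4–O bond and its configuration untouched, after which methanol protonates C3 and the lithium methoxide formed catalyses methanolysis of both trimethylsilyl ethers.

Step 7
Reactants: 11 tricyclic 4β,6,10-triol
Product: 13 trans-fused ketol dione, via cis-fused ketol dione 12 (not isolated)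
Conditions: PhI(OAc)2, CH2Cl2, 0 °C to rt; then DBU, rt to 40 °C
Reagents that add atoms: none
Why: Criegee-type glycol cleavage with a hypervalent iodine reagent is fast for the eclipsed cis-diol and releases the cyclobutane strain, and the amine base then epimerises C5 through the C6 enolate, the trans-fused isomer being favoured because C6 moves from the face of the isopropyl group to the face of the C4 hydroxyl group, to which its carbonyl oxygen becomes hydrogen-bonded.

Step 8
Reactants: 13 trans-fused ketol dione
Product: 14 4β,6α-diol 10-ketone
Conditions: Me4NBH(OAc)3, MeCN–AcOH, −20 to 0 °C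
Reagents that add atoms: none
Why: Evans–Saksena reduction: the C4 hydroxyl group exchanges onto boron and delivers hydride intramolecularly to the β face of C6, which gives the 1,3-anti diol with the 6α-hydroxyl group, while the C10 ketone has no hydroxyl group within reach and is inert to triacetoxyborohydride.

Step 9
Reactants: 14 4β,6α-diol 10-ketone; 15 4-methoxybenzoyl chloride
Product: 16 6α-anisoate 10-ketone
Conditions: 4-MeOC6H4COCl, Et3N, DMAP, CH2Cl2, 0 °C to reflux
Reagents that add atoms: 4-methoxybenzoyl chloride (15), COc1ccc(C(=O)Cl)cc1
Why: DMAP-catalysed acylation with an acid chloride takes place only at the secondary C6 hydroxyl group, because the tertiary C4 hydroxyl group next to the isopropyl group is too hindered to react.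

Step 10
Reactants: 16 6α-anisoate 10-ketone
Product: 17 C9=C10 silyl enol ether with C4–OTMS
Conditions: TMSOTf, Et3N, CH2Cl2, 0 °C
Reagents that add atoms: trimethylsilyl trifluoromethanesulfonate, C[Si](C)(C)OS(=O)(=O)C(F)(F)F
Why: Soft enolisation to a silyl enol ether: C10 can enolise only towards C9 because C1 is quaternary, the anisoate has no α-hydrogen, and the simultaneous silylation of the C4 hydroxyl group is harmless.

Step 11
Reactants: 17 C9=C10 silyl enol ether with C4–OTMS
Product: 19 dauc-8-en-10-one 6α-anisoate, via O-silyl enone 18 (not isolated)
Conditions: Pd(OAc)2, MeCN, rt; then HF·pyridine, 0 °C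
Reagents that add atoms: none
Why: Saegusa–Ito oxidation: divalent palladium attacks C9 of the silyl enol ether and β-hydride elimination of H8 gives the C8=C9 enone from either C8 epimer, which erases that centre, and buffered fluoride then frees the C4 hydroxyl group without a base that could trigger vinylogous loss of the anisoate.

Step 12
Reactants: 19 dauc-8-en-10-one 6α-anisoate
Product: 20 10β-allylic alcohol
Conditions: NaBH4, CeCl3·7H2O, MeOH, −40 to 0 °C
Reagents that add atoms: none
Why: Luche reduction gives clean 1,2-addition, and hydride should enter from the α face, anti to the neighbouring pseudoaxial C1 methyl group as in the reduction of steroidal 17-ketones, so the 10β-alcohol is expected, while any 10α-epimer that forms is already the target.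

Step 13
Reactants: 20 10β-allylic alcohol
Product: 21 10α-chloroacetate
Conditions: ClCH2CO2H, PPh3, DIAD, toluene, 0 °C to rt
Reagents that add atoms: chloroacetic acid, OC(=O)CCl
Why: Mitsunobu inversion with a strongly acidic carboxylic acid suited to hindered alcohols: the carboxylate attacks the allylic oxyphosphonium salt from the open α face, anti to the C1 methyl group, so that SN2 displacement and any ion-pair pathway both lead to the 10α-ester (compare the 17β to 17α inversion of steroidal alcohols), and the tertiary C4 hydroxyl group does not react.

Step 14
Reactants: 21 10α-chloroacetate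
Product: 22 target
Conditions: K2CO3 (cat), MeOH, 0 °C
Reagents that add atoms: none
Why: Transesterification: the chloroacetate is far more electrophilic than the electron-rich and hindered 4-methoxybenzoate, so brief methanolysis removes only the C10 ester, with retention at C10 because the C–O bond is not touched.

Compound list

1 | dimethyl 3-methylglutarate | COC(=O)CC(C)CC(=O)OC | starting material
2 | chlorotrimethylsilane | C[Si](C)(C)Cl | starting material
3 | 4-methyl-1,2-bis(trimethylsilyloxy)cyclopentene (achiral) | CC1CC(O[Si](C)(C)C)=C(O[Si](C)(C)C)C1 | intermediate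
4 | 3-methylcyclopent-2-enone | CC1=CC(=O)CC1 | starting material
5 | cis-anti-cis tricyclic ketone: cyclopentanone C1–C5 (C4=O), cyclobutane C1-C5-C6-C10, cyclopentane C6–C10; C1-methyl and H5 cis on the convex face; both OTMS groups (C6, C10) on the cyclobutane face that carries C2 and C4; C8-methyl cis to the OTMS groups | C[Si](C)(C)O[C@@]12C[C@@H](C)C[C@]1(O[Si](C)(C)C)[C@@]3(C)CCC(=O)[C@@H]23 | intermediate
6 | C3=C4 enol triflate of 5 | C[Si](C)(C)O[C@@]12C[C@@H](C)C[C@]1(O[Si](C)(C)C)[C@@]3(C)CC=C(OS(=O)(=O)C(F)(F)F)[C@@H]23 | intermediate
7 | isopropylmagnesium chloride | CC(C)[Mg]Cl | starting material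
8 | tricyclic alkene, C3=C4 with isopropyl on C4 | C[Si](C)(C)O[C@@]12C[C@@H](C)C[C@]1(O[Si](C)(C)C)[C@@]3(C)CC=C(C(C)C)[C@@H]23 | intermediate
9 | 3β,4β-epoxide of 8 (oxygen on the convex face, cis to H5 and to the C1-methyl) | C[Si](C)(C)O[C@@]12C[C@@H](C)C[C@]1(O[Si](C)(C)C)[C@@]3(C)C[C@@H]4O[C@]4(C(C)C)[C@@H]23 | intermediate
10 | tricyclic 4β-hydroxy-4α-isopropyl bis(trimethylsilyl) ether | C[Si](C)(C)O[C@@]12C[C@@H](C)C[C@]1(O[Si](C)(C)C)[C@@]3(C)CC[C@@](O)(C(C)C)[C@@H]23 | intermediate (not isolated)
11 | tricyclic 4β,6,10-triol (cis-cyclobutane-1,2-diol) | O[C@@]12C[C@@H](C)C[C@]1(O)[C@@]3(C)CC[C@@](O)(C(C)C)[C@@H]23 | intermediate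
12 | cis-fused (5β-H) 4β-hydroxy-4α-isopropyl-1β,8α-dimethylperhydroazulene-6,10-dione | O=C1C[C@@H](C)CC(=O)[C@@]2(C)CC[C@@](O)(C(C)C)[C@@H]12 | intermediate (not isolated)
13 | trans-fused (5α-H) 4β-hydroxy-4α-isopropyl-1β,8α-dimethylperhydroazulene-6,10-dione | O=C1C[C@@H](C)CC(=O)[C@@]2(C)CC[C@@](O)(C(C)C)[C@H]12 | intermediate
14 | trans-fused 4β,6α-dihydroxy 10-ketone | O[C@H]1C[C@@H](C)CC(=O)[C@@]2(C)CC[C@@](O)(C(C)C)[C@H]12 | intermediate
15 | 4-methoxybenzoyl chloride | COc1ccc(C(=O)Cl)cc1 | starting material
16 | 6α-(4-methoxybenzoyloxy)-4β-hydroxy 10-ketone | COc1ccc(C(=O)O[C@H]2C[C@@H](C)CC(=O)[C@@]3(C)CC[C@@](O)(C(C)C)[C@H]23)cc1 | intermediate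
17 | C9=C10 trimethylsilyl enol ether of 16 with C4–OTMS | COc1ccc(C(=O)O[C@H]2C[C@@H](C)C=C(O[Si](C)(C)C)[C@@]3(C)CC[C@@](O[Si](C)(C)C)(C(C)C)[C@H]23)cc1 | intermediate
18 | C8=C9 enone (C10=O) with C4–OTMS | COc1ccc(C(=O)O[C@H]2CC(C)=CC(=O)[C@@]3(C)CC[C@@](O[Si](C)(C)C)(C(C)C)[C@H]23)cc1 | intermediate (not isolated)
19 | 4β-hydroxy-6α-(4-methoxybenzoyloxy)dauc-8-en-10-one | COc1ccc(C(=O)O[C@H]2CC(C)=CC(=O)[C@@]3(C)CC[C@@](O)(C(C)C)[C@H]23)cc1 | intermediate
20 | 10β-alcohol (C10 epimer of the target, OH cis to the C1-methyl) | COc1ccc(C(=O)O[C@H]2CC(C)=C[C@H](O)[C@@]3(C)CC[C@@](O)(C(C)C)[C@H]23)cc1 | intermediate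
21 | 10α-chloroacetate of the target | COc1ccc(C(=O)O[C@H]2CC(C)=C[C@@H](OC(=O)CCl)[C@@]3(C)CC[C@@](O)(C(C)C)[C@H]23)cc1 | intermediate
22 | CNP0211568.1, (1S,4R,5S,6S,10R)-4β,10α-dihydroxy-6α-(4-methoxybenzoyloxy)dauc-8-ene | COc1ccc(C(=O)O[C@H]2CC(C)=C[C@@H](O)[C@@]3(C)CC[C@@](O)(C(C)C)[C@H]23)cc1 | target

Total step count: 14. Longest linear sequence: 14 steps (1 to 22).

Steps most likely to fail

Step 2 (new method).
- What may go wrong: the Lewis acid may be consumed by silyl transfer from 3. Ground-state conjugate addition may compete. The small five-membered enone may be shielded too weakly for high enantiomeric purity.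
- Fallback: it sets out from 3 and 4 and uses the known uncatalysed reaction. Direct irradiation (Pyrex-filtered light near 350 nm, pentane, −20 °C) gives 5 together with its mirror image, the enantiomeric adduct F1.
- The racemate is resolved by the sulfoximine method for ketones. Lithiated (S)-N,S-dimethyl-S-phenylsulfoximine adds to the convex face of C4 at −78 °C. This gives the β-hydroxysulfoximine of 5 F2 and the β-hydroxysulfoximine of the mirror-image ketone F3, which are diastereomers and are separated by chromatography.
- Heating F2 in toluene reverses the addition and returns enantiopure 5, where the route is rejoined.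

Step 7.
- What may go wrong: retro-aldol opening of the cyclopentane through the C4 alkoxide, or dehydration, may compete with the slow deprotonation of the hindered C5–H bond.
- Fallback: it sets out from 12, which is isolated after the PhI(OAc)2 stage. TESOTf and 2,6-lutidine (CH2Cl2, −78 °C) convert it into the cis-fused dione triethylsilyl ether F4.
- With the hydroxyl group masked no alkoxide can form, so DBU in warm toluene can act as long as needed to give the trans-fused dione triethylsilyl ether F5.
- HF·pyridine then returns 13, where the route is rejoined.

Step 13.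
- What may go wrong: the activated allylic alcohol may eliminate to a diene, undergo allylic transposition, or be displaced only sluggishly next to quaternary C1.
- Fallback: it sets out from 19, replaces substrate control plus inversion by reagent control, and makes no new compound (F0).
- Corey–Bakshi–Shibata reduction with (S)-2-methyl-CBS-oxazaborolidine and BH3·SMe2 (toluene, −40 °C) treats the quaternary C1 side as the large group. It should deliver hydride to the β face, which leads directly to 22 and bypasses 20 and 21.

Further compounds
F1 | step 2 | enantiomer of 5 | C[Si](C)(C)O[C@]12C[C@H](C)C[C@@]1(O[Si](C)(C)C)[C@]3(C)CCC(=O)[C@H]23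
F2 | step 2 | β-hydroxysulfoximine from 5 and the (S)-sulfoximine (CH2 on the convex face of C4, OH on the concave face) | C[Si](C)(C)O[C@@]12C[C@@H](C)C[C@]1(O[Si](C)(C)C)[C@@]3(C)CC[C@](O)(C[S@@](=O)(=NC)c4ccccc4)[C@@H]23
F3 | step 2 | β-hydroxysulfoximine from F1 and the (S)-sulfoximine | C[Si](C)(C)O[C@]12C[C@H](C)C[C@@]1(O[Si](C)(C)C)[C@]3(C)CC[C@@](O)(C[S@@](=O)(=NC)c4ccccc4)[C@H]23
F4 | step 7 | cis-fused 6,10-dione C4 triethylsilyl ether | O=C1C[C@@H](C)CC(=O)[C@@]2(C)CC[C@@](O[Si](CC)(CC)CC)(C(C)C)[C@@H]12
F5 | step 7 | trans-fused 6,10-dione C4 triethylsilyl ether | O=C1C[C@@H](C)CC(=O)[C@@]2(C)CC[C@@](O[Si](CC)(CC)CC)(C(C)C)[C@H]12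
F0 | step 13 | none | none
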